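Target cannot outgrow what pays for it. It cannot exceed the substrate charged, and on the suspect route, where one reagent enters with substrate and a second with intermediate B, it cannot exceed half the reagent charged, 0.0750 M.

| flask | substrate | reagent | remark | time |
|---|---|---|---|---|
| south-east | 0.030 M | 0.15 M | run made earlier |  |
| south-west | 0.11 M | 0.15 M | run made earlier |  |
| north-west | 0.42 M | 0.15 M | run made earlier |  |
| autumn | 0.025 M | 0.150 M |  | 30 h |
| midnight | 0.050 M | 0.150 M |  | 30 h |
| dawn | 0.10 M | 0.150 M |  | 30 h |
| spring | 0.20 M | 0.150 M |  | 30 h |
| dusk | 0.40 M | 0.150 M |  | 30 h |

| run | time / h | target / % | substrate / % |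
|---|---|---|---|
| south-east | 1.33 | 10.7 | 48.8 |
| south-east | 3.00 | 22.4 | 24.6 |
| south-east | 6.00 | 30.7 | 8.9 |
| south-east | 15.0 | 34.6 | 0.1 |
| south-west | 1.33 | 9.5 | 49.9 |
| south-west | 3.00 | 17.0 | 26.6 |
| south-west | 6.00 | 23.1 | 10.2 |
| south-west | 15.0 | 26.9 | 0.8 |
| north-west | 2.00 | 7.5 | 44.4 |
| north-west | 5.00 | 7.1 | 18.8 |
| north-west | 10.0 | 8.1 | 4.8 |
| north-west | 15.0 | 8.1 | 0.8 |

(scatter of a reading: 0.5 percentage points)

- on the list of suspects stand: substrate + reagent -> intermediate A; substrate -> side product A; substrate -> side product B; intermediate A -> intermediate B; reagent + intermediate B -> target; 2 reagent -> self-condensation product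
- "hardly changes" means that all values lie within two and a half points (for a concentration: within two and a half percent of the largest)

- [target] at the end for autumn, midnight, dawn, spring, dusk, in this order
- how the row runs (falls all the way / rises, then falls / hardly changes / falls, then rises / rises all the way)

1. Dilute extreme. The south-east run, at 0.030 M, gives as its last reading, at 15.0 h, a target share Y = 34.6%, with substrate at 0.1%. With substrate as the limiting reagent, the first line is [target] = Y·c, where c is the substrate charged.

2. Concentrated extreme. In the north-west run, target stands at 7.5% at 2.00 h and 8.1% at 15.0 h, while substrate falls from 44.4% to 0.8%. Target moves by 0.6 percentage points against a scatter of 0.5 points, so the later substrate goes elsewhere. The second line is flat, [target] = T = 0.0340 M, which lies lower than the bound above.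

3. The lines meet at 0.0983 M. This is the crossover loading c×, the substrate charge at which the flat line of the concentrated extreme takes over from the rising line of the dilute extreme.

4. The real flask rounds this corner. The south-west run, at 0.11 M, reads 0.0296 M, lower than both Y·c = 0.0381 M and T. This reckoning therefore puts autumn near 0.00865 M, dawn under the corner and dusk near T. It leaves open whether the row dips after the bend.

5. The forecast goes further than this reckoning, which names no shape, and gives 0.0089 M, 0.0163 M, 0.028 M, 0.038 M, 0.035 M, and the shape rises, then falls: “The absolute amount therefore probably peaks near 0.2 M, then falls slightly, though that fall is uncertain.”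

The flasks give 0.00891 M, 0.0169 M, 0.0297 M, 0.0375 M, 0.0340 M, and the shape rises, then falls.

    substrate + reagent → intermediate A (k = 0.0420 /M/min)
    substrate → side product A (k = 4.90 × 10⁻⁴ /min)
    substrate → side product B (k = 0.00430 /min)
    intermediate A → intermediate B (k = 0.0770 /min)
    reagent + intermediate B → target (k = 0.230 /M/min)
    2 reagent → self-condensation product (k = 0.0470 /M/min)

In autumn, at 0.254 c×, self-condensation had half its turnover up to 30.0 h behind it by 0.934 h and the loss to side product B by 1.74 h, and the flask ended at 0.00891 M of target. In dusk, at 4.07 c×, reagent stood at 0% of its charge at 30.0 h, intermediate B stood at 10.5% of the substrate charged, and target ended at 0.0340 M. The row turned at 0.21 M, twice c×.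

The data were computed with constants of no real substance, noise included.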